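**Retrosynthetic overview**
1. The triene side chain comes from an aldol condensation of a cis-fused γ-lactone (spanning O-1 and C-2) with a C11 dienal, followed by lactone reduction. The lactone comes from a rhodium-carbenoid C–H insertion of the C-1 diazoacetate, which sets C-2.
2. The C-1 hydroxyl is set by hydroxyl-directed reduction; the C-6 carbinol by MeLi addition to a spiro ketone.
3. The six-membered ring and the tetrasubstituted enal alkene form together in one rhodium-catalysed methylative alkyne/vinyl-ketone cyclization.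
4. C-5 and C-10 are set by a Claisen rearrangement of an enol ether made from a 2-chlorocyclopentene Weinreb amide and an (S)-allylic alcohol (itself from cross-metathesis and Suzuki coupling).
5. Ring order: cyclopentane (from cyclopentanone), then cyclohexane (step 13), then a temporary lactone (closed in step 19, opened in step 23).

Assumption: the target is read as (1R,2S,5S,6S,10R) with a (Z)-enal and a (2E,4E,6E) side chain; locants are those of spiro[4.5]decane (C1 = CHOH, C2 = CH carrying the side chain, C5 = spiro carbon, C6 = C(Me)OH, C9 = alkylidene carbon, C10 = CH carrying the hydroxypropyl group).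

**Route**

Step 1
Reactants: 1 cyclopentanone
Product: 2 2-chlorocyclopent-1-ene-1-carbaldehyde
Conditions: POCl3, DMF, CH2Cl2, 0 to 40 °C; aq. NaOAc
Reagents that add atoms: N,N-dimethylformamide CN(C)C=O; phosphoryl chloride O=P(Cl)(Cl)Cl
Why: Vilsmeier–Haack–Arnold chloroformylation of an enolisable ketone gives the β-chloro enal directly.

Step 2
Reactants: 2 2-chlorocyclopent-1-ene-1-carbaldehyde
Product: 3 2-chlorocyclopent-1-ene-1-carboxylic acid
Conditions: NaClO2, NaH2PO4, 2-methylbut-2-ene, t-BuOH/H2O, rt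
Reagents that add atoms: sodium chlorite [Na+].[O-]Cl=O
Why: Pinnick oxidation converts the enal into the acid without touching the vinyl chloride.

Step 3
Reactants: 3 2-chlorocyclopent-1-ene-1-carboxylic acid
Product: 5 2-chloro-N-methoxy-N-methylcyclopent-1-ene-1-carboxamide, via acid chloride 4 (not isolated)
Conditions: (COCl)2, cat. DMF, CH2Cl2, 0 °C to rt; then MeNHOMe·HCl, Et3N, 0 °C
Reagents that add atoms: N,O-dimethylhydroxylamine hydrochloride CNOC.Cl
Why: Standard acid chloride amidation gives the Weinreb amide that later delivers the vinyl ketone in one step.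

Step 4
Reactants: 6 ethynylmagnesium bromide; 7 trimethyl orthoformate
Product: 8 3,3-dimethoxyprop-1-yne
Conditions: THF/toluene, 60 °C; aq. NH4Cl
Reagents that add atoms: none
Why: Bodroux–Chichibabin displacement of one methoxide of the orthoester by the alkynyl Grignard gives the propargylic acetal, the masked form of the future aldehyde.

Step 5
Reactants: 8 3,3-dimethoxyprop-1-yne
Product: 9 1-bromo-3,3-dimethoxyprop-1-yne
Conditions: NBS, AgNO3 (10 mol %), acetone, rt
Reagents that add atoms: N-bromosuccinimide O=C1CCC(=O)N1Br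
Why: Silver-catalysed electrophilic bromination of the terminal alkyne C–H gives the 1-bromoalkyne.

Step 6
Reactants: 10 (2S)-but-3-ene-1,2-diol
Product: 11 (2S)-1-(tert-butyldimethylsilyloxy)but-3-en-2-ol
Conditions: TBSCl, imidazole, CH2Cl2, −20 °C
Reagents that add atoms: tert-butyldimethylsilyl chloride CC(C)(C)[Si](C)(C)Cl
Why: Selective silylation of the primary hydroxyl leaves the allylic carbinol, the single source of absolute configuration, free.

Step 7
Reactants: 12 vinylmagnesium bromide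
Product: 13 4,4,5,5-tetramethyl-2-vinyl-1,3,2-dioxaborolane
Conditions: i-PrOBpin, THF, −78 °C to rt; then HCl in Et2O
Reagents that add atoms: 2-isopropoxy-4,4,5,5-tetramethyl-1,3,2-dioxaborolane CC(C)OB1OC(C)(C)C(C)(C)O1
Why: Grignard borylation (ate complex, loss of isopropoxide) gives the vinyl boronate.

Step 8
Reactants: 11 (2S)-1-(tert-butyldimethylsilyloxy)but-3-en-2-ol; 13 4,4,5,5-tetramethyl-2-vinyl-1,3,2-dioxaborolane
Product: 14 (2S,3E)-1-(tert-butyldimethylsilyloxy)-4-(4,4,5,5-tetramethyl-1,3,2-dioxaborolan-2-yl)but-3-en-2-ol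
Conditions: second-generation Grubbs catalyst RuCl2(=CHPh)(PCy3)(SIMes) (5 mol %), CH2Cl2, 40 °C
Reagents that add atoms: none
Why: Olefin cross-metathesis of a terminal alkene with the vinyl boronate is E-selective and does not touch the carbinol stereocentre.

Step 9
Reactants: 14 (2S,3E)-alkenyl boronate; 9 1-bromo-3,3-dimethoxyprop-1-yne
Product: 15 (2S,3E)-1-(tert-butyldimethylsilyloxy)-7,7-dimethoxyhept-3-en-5-yn-2-ol
Conditions: Pd(PPh3)4 (5 mol %), K3PO4, THF/H2O, 50 °C
Reagents that add atoms: none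
Why: Suzuki–Miyaura coupling of the alkenyl boronate with the 1-bromoalkyne on zerovalent palladium retains the (E)-geometry and gives the enyne.

Step 10
Reactants: 5 2-chloro-N-methoxy-N-methylcyclopent-1-ene-1-carboxamide; 15 (2S,3E)-enynol
Product: 17 (1S)-1-[(2E,4R)-1-(tert-butyldimethylsilyloxy)-7,7-dimethoxyhept-2-en-5-yn-4-yl]-N-methoxy-N-methyl-2-oxocyclopentane-1-carboxamide, via allyl vinyl ether 16 (not isolated)
Conditions: NaH, THF, 0 °C to rt; then AcOH, o-xylene, 140 °C
Reagents that add atoms: none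
Why: Alkoxide addition–elimination on the β-chloro enamide keeps the (S)-carbinol, and the chair Claisen rearrangement of the ring-locked enol ether ((E)-alkene, CH2OTBS equatorial) transfers it to the (S)-quaternary carbon and the adjacent (R)-CH (future C5 and C10).

Step 11
Reactants: 17 keto amide
Product: 18 (1S)-1-[(2E,4R)-1-(tert-butyldimethylsilyloxy)-7,7-dimethoxyhept-2-en-5-yn-4-yl]-N-methoxy-N-methyl-2-(triethylsilyloxy)cyclopent-2-ene-1-carboxamide
Conditions: Et3SiOTf, Et3N, CH2Cl2, −78 to 0 °C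
Reagents that add atoms: triethylsilyl trifluoromethanesulfonate CC[Si](CC)(CC)OS(=O)(=O)C(F)(F)F
Why: Soft enolisation can only go away from the quaternary carbon, so silyl enol ether formation masks the ring ketone for the next three steps.

Step 12
Reactants: 18 silyl enol ether amide; 12 vinylmagnesium bromide
Product: 19 1-{(1S)-1-[(2E,4R)-1-(tert-butyldimethylsilyloxy)-7,7-dimethoxyhept-2-en-5-yn-4-yl]-2-(triethylsilyloxy)cyclopent-2-en-1-yl}prop-2-en-1-one
Conditions: THF, 0 °C; inverse quench into cold aq. NH4Cl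
Reagents that add atoms: none
Why: Weinreb ketone synthesis: the chelated tetrahedral adduct stops at the vinyl ketone stage.

Step 13
Reactants: 19 ynenone
Product: 20 (5S,10R)-10-[(E)-3-(tert-butyldimethylsilyloxy)prop-1-enyl]-9-[(Z)-1,1-dimethoxypropan-2-ylidene]-1-(triethylsilyloxy)spiro[4.5]dec-1-en-6-one
Conditions: [Rh(cod)Cl]2 (5 mol %), Me2Zn (slow addition), THF, 0 °C to rt; aq. NH4Cl
Reagents that add atoms: dimethylzinc C[Zn]C
Why: Proposed new method: a monovalent-rhodium, Me2Zn-driven methylative cyclization of a 3-oxo-1,6-enyne, in which Me–Rh (from transmetalation) adds syn across the alkyne with Rh on the carbon next to C10 (the regiochemistry held by chelation of the vinyl ketone), the alkenyl–Rh adds 1,4 to the tethered vinyl ketone in 6-endo-trig fashion at the terminal β-carbon, and zinc takes over the rhodium enolate to turn the catalyst over, so CH3 ends cis to C8 and the acetal carbon cis to C10 with C5/C10 untouched; the closest known reactions are the rhodium-catalysed arylative cyclization of alkyne-tethered enoates with arylboron reagents and the nickel-catalysed alkylative cyclization of alkynyl enones with organozincs (both exo-mode), and what is new is methyl transfer from rhodium to an internal alkyne combined with endo-mode enone capture.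

Step 14
Reactants: 20 spiro ketone
Product: 22 (5R,6S,10R)-10-[(E)-3-(tert-butyldimethylsilyloxy)prop-1-enyl]-9-[(Z)-1,1-dimethoxypropan-2-ylidene]-6-hydroxy-6-methylspiro[4.5]decan-1-one, via tertiary alcohol 21 (not isolated)
Conditions: MeLi, CeCl3, THF, −78 °C; then AcOH, Bu4NF, THF, 0 °C
Reagents that add atoms: methyllithium [Li]C
Why: Organocerium 1,2-addition should come from the face opposite the C10 chain, which 1,3-allylic strain with the exocyclic acetal group holds axial, so CH3 ends cis to C4 and OH cis to C1; buffered fluoride then cleaves the silyl enol ether to the cyclopentanone.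

Step 15
Reactants: 22 hydroxy ketone
Product: 23 (5R,6S,10R)-10-[3-(tert-butyldimethylsilyloxy)propyl]-9-[(Z)-1,1-dimethoxypropan-2-ylidene]-6-hydroxy-6-methylspiro[4.5]decan-1-one
Conditions: H2 (1 atm), RhCl(PPh3)3 (5 mol %), benzene/EtOH, rt
Reagents that add atoms: none
Why: Homogeneous hydrogenation with RhCl(PPh3)3 saturates the disubstituted alkene and leaves the tetrasubstituted one.

Step 16
Reactants: 23 hydroxy ketone
Product: 24 (1R,5S,6S,10R)-10-[3-(tert-butyldimethylsilyloxy)propyl]-9-[(Z)-1,1-dimethoxypropan-2-ylidene]-6-methylspiro[4.5]decane-1,6-diol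
Conditions: Me4NBH(OAc)3, AcOH/MeCN, −20 °C
Reagents that add atoms: none
Why: Evans–Saksena reduction: the C6 hydroxyl binds boron and delivers hydride to the face of C1 on which C6 lies, giving the 1,3-anti diol with the (1R)-hydroxyl cis to C10.

Step 17
Reactants: 24 diol; 25 bromoacetyl bromide
Product: 27 (1R,5S,6S,10R)-10-[3-(tert-butyldimethylsilyloxy)propyl]-9-[(Z)-1,1-dimethoxypropan-2-ylidene]-6-hydroxy-6-methylspiro[4.5]decan-1-yl diazoacetate, via bromoacetate 26 (not isolated)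
Conditions: NaHCO3, MeCN, 0 °C; then TsNHNHTs, DBU, THF, 0 °C
Reagents that add atoms: N,N'-ditosylhydrazine Cc1ccc(cc1)S(=O)(=O)NNS(=O)(=O)c1ccc(C)cc1
Why: The secondary hydroxyl is acylated in preference to the tertiary one, and the bromoacetate becomes the diazoacetate by N-alkylation of the hydrazine and double sulfinate elimination (Fukuyama diazoacetate synthesis).

Step 18
Reactants: 27 hydroxy diazoacetate
Product: 28 (1R,5S,6S,10R)-10-[3-(tert-butyldimethylsilyloxy)propyl]-9-[(Z)-1,1-dimethoxypropan-2-ylidene]-6-methyl-6-(trimethylsilyloxy)spiro[4.5]decan-1-yl diazoacetate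
Conditions: 1-(trimethylsilyl)imidazole, CH2Cl2, rt
Reagents that add atoms: 1-(trimethylsilyl)imidazole C[Si](C)(C)n1ccnc1
Why: Neutral silyl transfer caps the tertiary hydroxyl, which would otherwise undergo O–H insertion, without harming the diazo ester.

Step 19
Reactants: 28 diazoacetate
Product: 29 cis-fused γ-lactone, (1R,2S,5S,6S,10R)-configured spirodecane in which O-1 and C-2 are bridged by C(=O)CH2 and which carries 6-methyl, 6-(trimethylsilyloxy), 10-[3-(tert-butyldimethylsilyloxy)propyl] and 9-[(Z)-1,1-dimethoxypropan-2-ylidene]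
Conditions: Rh2(cap)4 (cap = caprolactamate, 1 mol %), CH2Cl2, 40 °C, slow addition of 28
Reagents that add atoms: none
Why: The divalent-rhodium carbenoid inserts into the only C–H bond 1,5 to it (H-2 on the face of the ester oxygen; the other neighbour is quaternary), so the γ-lactone is necessarily cis-fused and C2 is set (S) (intramolecular carbenoid C–H insertion).

Step 20
Reactants: 30 (2E)-pent-2-en-4-yn-1-ol; 31 1-bromo-3-methylbut-2-ene
Product: 33 (2E,4E)-4,8-dimethylnona-2,4,7-trien-1-ol, via alkenylalane 32 (not isolated)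
Conditions: Me3Al, Cp2ZrCl2 (20 mol %), ClCH2CH2Cl, 0 °C to rt; then 31, Pd(PPh3)4 (5 mol %), THF, rt; aq. potassium sodium tartrate
Reagents that add atoms: trimethylaluminum C[Al](C)C
Why: Zirconium-catalysed syn-methylalumination puts CH3 on the internal alkyne carbon, and zerovalent-palladium coupling of the alkenylalane with the primary end of the allyl bromide keeps the (E)-geometry (Negishi carboalumination and alkenyl–allyl cross-coupling).

Step 21
Reactants: 33 dienol
Product: 34 (2E,4E)-4,8-dimethylnona-2,4,7-trienal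
Conditions: MnO2, CH2Cl2, rt
Reagents that add atoms: none
Why: Allylic oxidation with MnO2 gives the dienal without moving the skipped diene.

Step 22
Reactants: 29 γ-lactone; 34 dienal
Product: 37 (E)-α-[(2E,4E)-4,8-dimethylnona-2,4,7-trienylidene] derivative of lactone 29, via aldol adduct 35 (not isolated), via mesylate 36 (not isolated)
Conditions: LiN(i-Pr)2, THF, −78 °C; 34; then MsCl, −78 to 0 °C; then DBU, rt
Reagents that add atoms: none
Why: Aldol addition of the lactone enolate and E1cB loss of mesylate give the thermodynamically preferred (E)-alkylidene lactone with the chain anti to the carbonyl, that is cis to C2 (aldol condensation).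

Step 23
Reactants: 37 alkylidene lactone
Product: 38 (1R,2S,5S,6S,10R)-10-[3-(tert-butyldimethylsilyloxy)propyl]-9-[(Z)-1,1-dimethoxypropan-2-ylidene]-2-[(2E,4E,6E)-1-hydroxy-6,10-dimethylundeca-2,4,6,9-tetraen-2-yl]-6-methyl-6-(trimethylsilyloxy)spiro[4.5]decan-1-ol
Conditions: i-Bu2AlH, CH2Cl2, −78 to −20 °C; aq. potassium sodium tartrate
Reagents that add atoms: none
Why: 1,2-Reduction of the unsaturated lactone gives the primary allylic alcohol and frees the C1 hydroxyl while acetal and silyl ethers survive (lactone-to-diol reduction).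

Step 24
Reactants: 38 protected tetraol acetal
Product: 39 (2Z)-2-{(1R,2S,5S,6S,10R)-1,6-dihydroxy-2-[(2E,4E,6E)-1-hydroxy-6,10-dimethylundeca-2,4,6,9-tetraen-2-yl]-10-(3-hydroxypropyl)-6-methylspiro[4.5]decan-9-ylidene}propanal
Conditions: AcOH/THF/H2O (3:1:1), rt
Reagents that add atoms: water O
Why: Mild aqueous acid removes the primary TBS and tertiary TMS ethers and hydrolyses the allylic dimethyl acetal to the (Z)-enal without moving the tetrasubstituted alkene (global acidic deprotection).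

**Compound list**

1 | cyclopentanone | O=C1CCCC1 | starting material
2 | 2-chlorocyclopent-1-ene-1-carbaldehyde | O=CC1=C(Cl)CCC1 | intermediate
3 | 2-chlorocyclopent-1-ene-1-carboxylic acid | OC(=O)C1=C(Cl)CCC1 | intermediate
4 | 2-chlorocyclopent-1-ene-1-carbonyl chloride | ClC(=O)C1=C(Cl)CCC1 | intermediate
5 | 2-chloro-N-methoxy-N-methylcyclopent-1-ene-1-carboxamide | CON(C)C(=O)C1=C(Cl)CCC1 | intermediate
6 | ethynylmagnesium bromide | C#C[Mg]Br | starting material
7 | trimethyl orthoformate | COC(OC)OC | starting material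
8 | 3,3-dimethoxyprop-1-yne | C#CC(OC)OC | intermediate
9 | 1-bromo-3,3-dimethoxyprop-1-yne | BrC#CC(OC)OC | intermediate
10 | (2S)-but-3-ene-1,2-diol | C=C[C@H](O)CO | starting material
11 | (2S)-1-(tert-butyldimethylsilyloxy)but-3-en-2-ol | C=C[C@H](O)CO[Si](C)(C)C(C)(C)C | intermediate
12 | vinylmagnesium bromide | C=C[Mg]Br | starting material
13 | 4,4,5,5-tetramethyl-2-vinyl-1,3,2-dioxaborolane | C=CB1OC(C)(C)C(C)(C)O1 | intermediate
14 | (2S,3E)-1-(tert-butyldimethylsilyloxy)-4-(4,4,5,5-tetramethyl-1,3,2-dioxaborolan-2-yl)but-3-en-2-ol | CC(C)(C)[Si](C)(C)OC[C@@H](O)/C=C/B1OC(C)(C)C(C)(C)O1 | intermediate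
15 | (2S,3E)-1-(tert-butyldimethylsilyloxy)-7,7-dimethoxyhept-3-en-5-yn-2-ol | CC(C)(C)[Si](C)(C)OC[C@@H](O)/C=C/C#CC(OC)OC | intermediate
16 | N-methoxy-N-methyl-2-{[(2S,3E)-1-(tert-butyldimethylsilyloxy)-7,7-dimethoxyhept-3-en-5-yn-2-yl]oxy}cyclopent-1-ene-1-carboxamide | CON(C)C(=O)C1=C(O[C@H](CO[Si](C)(C)C(C)(C)C)/C=C/C#CC(OC)OC)CCC1 | intermediate
17 | (1S)-1-[(2E,4R)-1-(tert-butyldimethylsilyloxy)-7,7-dimethoxyhept-2-en-5-yn-4-yl]-N-methoxy-N-methyl-2-oxocyclopentane-1-carboxamide | O=C1CCC[C@]1(C(=O)N(C)OC)[C@@H](C#CC(OC)OC)/C=C/CO[Si](C)(C)C(C)(C)C | intermediate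
18 | (1S)-1-[(2E,4R)-1-(tert-butyldimethylsilyloxy)-7,7-dimethoxyhept-2-en-5-yn-4-yl]-N-methoxy-N-methyl-2-(triethylsilyloxy)cyclopent-2-ene-1-carboxamide | CC[Si](CC)(CC)OC1=CCC[C@]1(C(=O)N(C)OC)[C@@H](C#CC(OC)OC)/C=C/CO[Si](C)(C)C(C)(C)C | intermediate
19 | 1-{(1S)-1-[(2E,4R)-1-(tert-butyldimethylsilyloxy)-7,7-dimethoxyhept-2-en-5-yn-4-yl]-2-(triethylsilyloxy)cyclopent-2-en-1-yl}prop-2-en-1-one | CC[Si](CC)(CC)OC1=CCC[C@]1(C(=O)C=C)[C@@H](C#CC(OC)OC)/C=C/CO[Si](C)(C)C(C)(C)C | intermediate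
20 | (5S,10R)-10-[(E)-3-(tert-butyldimethylsilyloxy)prop-1-enyl]-9-[(Z)-1,1-dimethoxypropan-2-ylidene]-1-(triethylsilyloxy)spiro[4.5]dec-1-en-6-one | CC[Si](CC)(CC)OC1=CCC[C@]12[C@H](/C=C/CO[Si](C)(C)C(C)(C)C)/C(=C(/C)C(OC)OC)CCC2=O | intermediate
21 | (5R,6S,10R)-10-[(E)-3-(tert-butyldimethylsilyloxy)prop-1-enyl]-9-[(Z)-1,1-dimethoxypropan-2-ylidene]-6-methyl-1-(triethylsilyloxy)spiro[4.5]dec-1-en-6-ol | CC[Si](CC)(CC)OC1=CCC[C@]12[C@H](/C=C/CO[Si](C)(C)C(C)(C)C)/C(=C(/C)C(OC)OC)CC[C@]2(C)O | intermediate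
22 | (5R,6S,10R)-10-[(E)-3-(tert-butyldimethylsilyloxy)prop-1-enyl]-9-[(Z)-1,1-dimethoxypropan-2-ylidene]-6-hydroxy-6-methylspiro[4.5]decan-1-one | O=C1CCC[C@]12[C@H](/C=C/CO[Si](C)(C)C(C)(C)C)/C(=C(/C)C(OC)OC)CC[C@]2(C)O | intermediate
23 | (5R,6S,10R)-10-[3-(tert-butyldimethylsilyloxy)propyl]-9-[(Z)-1,1-dimethoxypropan-2-ylidene]-6-hydroxy-6-methylspiro[4.5]decan-1-one | O=C1CCC[C@]12[C@H](CCCO[Si](C)(C)C(C)(C)C)/C(=C(/C)C(OC)OC)CC[C@]2(C)O | intermediate
24 | (1R,5S,6S,10R)-10-[3-(tert-butyldimethylsilyloxy)propyl]-9-[(Z)-1,1-dimethoxypropan-2-ylidene]-6-methylspiro[4.5]decane-1,6-diol | C1CC[C@]2([C@H](CCCO[Si](C)(C)C(C)(C)C)/C(=C(/C)C(OC)OC)CC[C@]2(C)O)[C@@H]1O | intermediate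
25 | bromoacetyl bromide | BrCC(Br)=O | starting material
26 | C1 bromoacetate of diol 24 | C1CC[C@]2([C@H](CCCO[Si](C)(C)C(C)(C)C)/C(=C(/C)C(OC)OC)CC[C@]2(C)O)[C@@H]1OC(=O)CBr | intermediate
27 | C1 diazoacetate of diol 24 (6-OH free) | C1CC[C@]2([C@H](CCCO[Si](C)(C)C(C)(C)C)/C(=C(/C)C(OC)OC)CC[C@]2(C)O)[C@@H]1OC(=O)C=[N+]=[N-] | intermediate
28 | C1 diazoacetate, 6-O-trimethylsilyl ether | C1CC[C@]2([C@H](CCCO[Si](C)(C)C(C)(C)C)/C(=C(/C)C(OC)OC)CC[C@]2(C)O[Si](C)(C)C)[C@@H]1OC(=O)C=[N+]=[N-] | intermediate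
29 | cis-fused γ-lactone (O-1/C-2 bridged by C(=O)CH2; 1R,2S,5S,6S,10R) | O=C1C[C@@H]2CC[C@]3([C@H](CCCO[Si](C)(C)C(C)(C)C)/C(=C(/C)C(OC)OC)CC[C@]3(C)O[Si](C)(C)C)[C@@H]2O1 | intermediate
30 | (2E)-pent-2-en-4-yn-1-ol | C#C/C=C/CO | starting material
31 | 1-bromo-3-methylbut-2-ene | CC(C)=CCBr | starting material
32 | dimethylaluminum alkoxide of (2E,4E)-5-(dimethylalumanyl)-4-methylpenta-2,4-dien-1-ol | C[Al](C)OC/C=C/C(C)=C/[Al](C)C | intermediate
33 | (2E,4E)-4,8-dimethylnona-2,4,7-trien-1-ol | CC(C)=CC/C=C(C)/C=C/CO | intermediate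
34 | (2E,4E)-4,8-dimethylnona-2,4,7-trienal | CC(C)=CC/C=C(C)/C=C/C=O | intermediate
35 | aldol adduct of 29 and 34 (new carbinol and α-carbon as a mixture) | CC(C)=CC/C=C(C)/C=C/C(O)C1C(=O)O[C@@H]2[C@H]1CC[C@]23[C@H](CCCO[Si](C)(C)C(C)(C)C)/C(=C(/C)C(OC)OC)CC[C@]3(C)O[Si](C)(C)C | intermediate
36 | mesylate of 35 | CC(C)=CC/C=C(C)/C=C/C(OS(C)(=O)=O)C1C(=O)O[C@@H]2[C@H]1CC[C@]23[C@H](CCCO[Si](C)(C)C(C)(C)C)/C(=C(/C)C(OC)OC)CC[C@]3(C)O[Si](C)(C)C | intermediate
37 | (E)-α-[(2E,4E)-4,8-dimethylnona-2,4,7-trienylidene] lactone | CC(C)=CC/C=C(C)/C=C/C=C1/C(=O)O[C@@H]2[C@H]1CC[C@]23[C@H](CCCO[Si](C)(C)C(C)(C)C)/C(=C(/C)C(OC)OC)CC[C@]3(C)O[Si](C)(C)C | intermediate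
38 | (1R,2S,5S,6S,10R)-10-[3-(tert-butyldimethylsilyloxy)propyl]-9-[(Z)-1,1-dimethoxypropan-2-ylidene]-2-[(2E,4E,6E)-1-hydroxy-6,10-dimethylundeca-2,4,6,9-tetraen-2-yl]-6-methyl-6-(trimethylsilyloxy)spiro[4.5]decan-1-ol | CC(C)=CC/C=C(C)/C=C/C=C(/CO)[C@@H]1CC[C@]2([C@H](CCCO[Si](C)(C)C(C)(C)C)/C(=C(/C)C(OC)OC)CC[C@]2(C)O[Si](C)(C)C)[C@@H]1O | intermediate
39 | (2Z)-2-{(1R,2S,5S,6S,10R)-1,6-dihydroxy-2-[(2E,4E,6E)-1-hydroxy-6,10-dimethylundeca-2,4,6,9-tetraen-2-yl]-10-(3-hydroxypropyl)-6-methylspiro[4.5]decan-9-ylidene}propanal | CC(C)=CC/C=C(C)/C=C/C=C(/CO)[C@@H]1CC[C@]2([C@H](CCCO)/C(=C(/C)C=O)CC[C@]2(C)O)[C@@H]1O | target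

**Step count**
Total step count: 24. Longest linear sequence: 16 steps (steps 1–3, or 6, 8, 9, or 4, 5, 9, followed by 10–19 and 22–24).

**Three steps most likely to fail**

Step 13 (the new cyclization). Direct conjugate methylation of the vinyl ketone or the wrong regiochemistry of alkyne methylmetalation could win. The fallback uses only known reaction types, sets out from 18 and comes back at 20. Ethynylmagnesium bromide 6 is added to Weinreb amide 18 to give the ynone F1. LiI and AcOH in MeCN add HI across the ynone to give the (Z)-β-iodo enone F2. Pd(PPh3)4, (MeBO)3 and K2CO3 in dioxane at 80 °C then effect oxidative addition, 6-exo-dig syn-carbopalladation of the internal alkyne and Suzuki methylation of the alkenylpalladium, giving the dienone F3 with the same alkene geometry as in 20. Conjugate reduction of the ring enone with [(Ph3P)CuH]6 gives 20.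

Step 14 (facial selectivity of methyl addition). If axial attack or enolisation dominates, the fallback sets out from 20 and comes back at 22. Dimethylsulfoxonium methylide (Me3S(O)I, NaH, DMSO) adds reversibly and closes from the equatorially bonded betaine to the spiro-epoxide F4. LiEt3BH opens F4 at the CH2 terminus to tertiary alcohol 21, and AcOH/Bu4NF then gives 22.

Step 19 (carbenoid C–H insertion). Insertion into the allylic C10–H (δ-lactone) or carbene dimerisation may compete. The fallback sets out from 23 and comes back at 29. Me3SiOTf and 2,6-lutidine give the silyl ether ketone F5. LiN(i-Pr)2 and then methyl bromoacetate alkylate the only enolisable position (C2) to give the keto ester F6. Citric acid in MeOH removes the silyl group to give the hydroxy keto ester F7, whose C2 epimers interconvert through the enol. Me4NBH(OAc)3 again delivers hydride from the C6–OH face, and only the cis hydroxy ester can close, giving the hydroxy lactone F8. 1-(Trimethylsilyl)imidazole converts F8 into 29.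

**Further compounds**

F1 | step 13 | 1-{(1S)-1-[(2E,4R)-1-(tert-butyldimethylsilyloxy)-7,7-dimethoxyhept-2-en-5-yn-4-yl]-2-(triethylsilyloxy)cyclopent-2-en-1-yl}prop-2-yn-1-one | CC[Si](CC)(CC)OC1=CCC[C@]1(C(=O)C#C)[C@@H](C#CC(OC)OC)/C=C/CO[Si](C)(C)C(C)(C)C
F2 | step 13 | (2Z)-3-iodo-1-{(1S)-1-[(2E,4R)-1-(tert-butyldimethylsilyloxy)-7,7-dimethoxyhept-2-en-5-yn-4-yl]-2-(triethylsilyloxy)cyclopent-2-en-1-yl}prop-2-en-1-one | CC[Si](CC)(CC)OC1=CCC[C@]1(C(=O)/C=C\I)[C@@H](C#CC(OC)OC)/C=C/CO[Si](C)(C)C(C)(C)C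
F3 | step 13 | (5S,10R)-10-[(E)-3-(tert-butyldimethylsilyloxy)prop-1-enyl]-9-[(Z)-1,1-dimethoxypropan-2-ylidene]-1-(triethylsilyloxy)spiro[4.5]deca-1,7-dien-6-one | CC[Si](CC)(CC)OC1=CCC[C@]12[C@H](/C=C/CO[Si](C)(C)C(C)(C)C)/C(=C(/C)C(OC)OC)C=CC2=O
F4 | step 14 | spiro-epoxide of 20 at C6 (oxirane CH2 cis to C4, oxygen cis to C1) | CC[Si](CC)(CC)OC1=CCC[C@]12[C@H](/C=C/CO[Si](C)(C)C(C)(C)C)/C(=C(/C)C(OC)OC)CC[C@@]23CO3
F5 | step 19 | (5R,6S,10R)-10-[3-(tert-butyldimethylsilyloxy)propyl]-9-[(Z)-1,1-dimethoxypropan-2-ylidene]-6-methyl-6-(trimethylsilyloxy)spiro[4.5]decan-1-one | O=C1CCC[C@]12[C@H](CCCO[Si](C)(C)C(C)(C)C)/C(=C(/C)C(OC)OC)CC[C@]2(C)O[Si](C)(C)C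
F6 | step 19 | methyl 2-[1-oxo-spirodecan-2-yl]acetate derived from F5 (C2 epimers) | COC(=O)CC1CC[C@]2([C@H](CCCO[Si](C)(C)C(C)(C)C)/C(=C(/C)C(OC)OC)CC[C@]2(C)O[Si](C)(C)C)C1=O
F7 | step 19 | 6-hydroxy keto ester from F6 (C2 epimers) | COC(=O)CC1CC[C@]2([C@H](CCCO[Si](C)(C)C(C)(C)C)/C(=C(/C)C(OC)OC)CC[C@]2(C)O)C1=O
F8 | step 19 | cis-fused γ-lactone with free 6-hydroxyl (29 without the trimethylsilyl group) | O=C1C[C@@H]2CC[C@]3([C@H](CCCO[Si](C)(C)C(C)(C)C)/C(=C(/C)C(OC)OC)CC[C@]3(C)O)[C@@H]2O1
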